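We begin with where the flask stops.

all flasks: Z 0.70 mM

| charge | Q | G | remark | time |
|---|---|---|---|---|
| green | 0.039 M | 8.4 mM | run made earlier |  |
| blue | 0.062 M | 8.4 mM | run made earlier |  |
| violet | 0.028 M | 4.2 mM | run made earlier |  |
| flask | 0.028 M | 8.40 mM |  | 3.0 d |

- green (time / d: D / %, Q / %): 0.625: 7.9, 91.9; 1.25: 8.5, 91.1; 2.00: 8.9, 91.6; 3.00: 9.0, 91.6; 4.00: 8.9, 90.7
- blue (time / d: D / %, Q / %): 0.250: 8.5, 91.8; 0.500: 7.9, 91.1; 1.04: 8.8, 91.0; 2.08: 8.9, 91.2; 4.00: 7.9, 92.1
- violet (time / d: D / %, Q / %): 0.333: 15.4, 85.1; 0.833: 14.6, 85.1; 1.67: 15.6, 85.5; 2.50: 14.8, 85.5; 4.00: 14.4, 84.2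

(standard deviation of a reading: 0.5 percentage points)

- average number of monomer units in a chain (chains begun, living or dead) at 3.0 d
- part of the Q that has reacted at 3.0 d

- the average divides the monomer in chains by the number of chains begun, living and dead together
- the earlier runs do not show the number of chains; that part of a forecast is a guess

In the green run D reads 7.9 % at 0.625 d and 8.9 % at 4.00 d, so we take 3.0 d to lie on a level and ask for the end state. The mean D readings of green and blue are 8.64 % and 8.40 %, although their c_Q differ. Violet, with half the G, reads 15.0 %.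

So we fold the charges into one number, the stopping ratio s = c_Z/c_G: Z charged set against G charged, read as the part of Q that reacts before growth stops. Green gives 8.33 %, close to its level. Violet gives 16.7 %, which lies 1.7 percentage points above its reading, more than the scatter of 0.5 points, so one number is not quite enough.

This flask has the s of green, so we expect c near 8.33 %. If each Z begins one chain, dp is 3.33, which is a guess.

The forecast, holding that “G sets the limit, roughly as 1/G”, gives c of 8.5 % and dp of 3.4, both slightly above our figures.

The flask gives c of 8.43 % and dp of 4.35, a dp above the forecast's.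

    Q + Z → E + D (k = 31.7 /M/h)
    Q + E → D + E, rate k2*[E]*[Q] (k = 159 /M/h)
    E + G → J (k = 156 /M/h)
    2 Z → L (k = 393 /M/h)

At 0.0610 d the half-life of E by its step with G is 0.55 h, against 1.3 d for Q by growth. At 3.00 d E stands at 0 M and Q at 92 % of its charge, while Z, the limiting reagent, stands at 0 % of its charge: of the 0.70 mM of Z charged, part lies in J at 5.43 × 10⁻⁴ M and the rest in L at 7.86 × 10⁻⁵ M, two Z in each L, together 0.700 mM. In this flask s is 8.33 % and c is 8.43 %. In the same flask with 0.0050 M of G, s is 14.0 % and c is 12.8 %.

Readings and results were computed from invented constants; noise was put on by code.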